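The data were computed from invented constants, and the scatter is random.

3 questions are asked of this flask, and the loss of D and E together is the one the readings can answer.

| flask | D | E | J | X | remark | time |
|---|---|---|---|---|---|---|
| Saturday's | 0.25 M | 0.25 M | 0.55 M | 6.3 mM | run made earlier |  |
| Tuesday's | 0.25 M | 0.25 M | 0.55 M | 9.9 mM | run made earlier |  |
| Wednesday's | 0.12 M | 0.12 M | 0.55 M | 4.5 mM | run made earlier |  |
| flask | 0.25 M | 0.25 M | 0.550 M | 4.5 mM |  | 10 h |

- Saturday's (time / h: D / %, E / %): 0.667: 48.7, 49.6; 2.00: 47.6, 47.4; 4.00: 45.4, 45.9; 6.00: 43.0, 43.9; 8.00: 42.8, 43.0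
- Tuesday's (time / h: D / %, E / %): 0.667: 49.0, 49.4; 1.33: 47.5, 48.7; 2.50: 47.3, 46.4; 4.00: 45.3, 45.3; 8.00: 41.9, 41.9
- Wednesday's (time / h: D / %, E / %): 1.50: 48.5, 48.2; 3.00: 46.4, 46.1; 5.00: 44.6, 44.8; 6.00: 43.8, 44.8; 8.00: 43.0, 41.6

(scatter of a reading: 0.5 percentage points)

- J is single-handed; D and E are mirror images of each other, charged as a racemate, each of them at the stated concentration
- steps that have been proposed: J + D -> Q; J + E -> L; D + X <-> E + X; Q <-> L; J -> Z; 2 J -> G
- an excess is the difference of the two amounts in percent of their sum
- an excess is below zero if the other one leads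
- the handed part of J does not stay in what it makes, so the products of the two hands are mirror images too

- part of the D and E charged together that has reacted at 10 h
- excess of Q over L in the product at 10 h
- excess of E over D among what is left of the two at 10 h

We work in fractions of the D and E charged. On Saturday and Tuesday the two together stood on average at 90.9% at 4.00 h. That gives the quantity we carry, the early loss rate, the share lost per hour averaged over those first hours in runs charged with J at 0.550 M, an average pseudo-first-order constant and not the rate at the charge itself: 0.0237 /h. Wednesday's charge, about half of theirs, still kept 84.6% at 8.00 h, so the loss goes with what is there.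

Run straight on, this rate gives 21.1% reacted at 10 h. But the loss slows: from 4.00 h to 8.00 h those two runs fell to 84.8%, a rate of 0.0175 /h, lower than the early one. So we keep what was read and reckon just the last stretch as a correction, 2.9 percentage points, which makes 18.1%. That rate may still be falling, so the figure may be a little high, but it acts on a small step. D and E track each other within the scatter, so we put eS at zero. Q and L were not read, and we give no figure for eP.

The forecast gave 18%, 30% and 0.3%, and held that “eP is poorly determined”. The flask gives 16.9%, 2.14% and 0.0660%.

    J + D → Q (k = 0.0710 /M/h)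
    J + E → L (k = 0.0410 /M/h)
    D + X ⇌ E + X, rate k3*[X]*[D] forward; the back reaction follows from the equilibrium constant (k = 530 /M/h)
    Q ⇌ L (k = 0.400 /h)
    J → Z (k = 5.00 × 10⁻⁵ /h)
    2 J → G (k = 0.110 /M/h)

Over 10 h this flask lost 0.0185 /h on average, less than the early rate, with J down to 37.6% of its charge. A neighbouring flask, the same but with 0.14 M of J, holds a quarter of that J. Scaling the early rate by this fraction gives 5.85% reacted at 10 h, and the neighbour gives 5.89%. Its J stands at 60.1% of its own charge at 10.0 h, while the first flask's stands at 56.0% at 5.00 h.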